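Readings and results come from a simulation on assumed constants, and the scatter is random.

3 questions stand: two orders at the south-east charge and one yield in the west flask. Substrate and partner make target in a closed, stirred flask at constant temperature, and target is what is read.

| flask | substrate | partner | time |
|---|---|---|---|
| south-east | 0.120 M | 0.240 M |  |
| south-west | 0.0480 M | 0.168 M |  |
| east | 0.240 M | 0.240 M |  |
| north | 0.120 M | 0.480 M |  |
| west | 0.420 M | 0.240 M | 130 min |

| run | time / min | [target] / M |
|---|---|---|
| south-east run | 4.7 | 0.0024 |
| south-east run | 14 | 0.0106 |
| south-east run | 27 | 0.0288 |
| south-east run | 43 | 0.0460 |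
| south-east run | 61 | 0.0593 |
| south-east run | 82 | 0.0670 |
| south-east run | 100 | 0.0719 |
| south-east run | 130 | 0.0747 |
| south-west run | 4.7 | 0.0014 |
| south-west run | 14 | 0.0023 |
| south-west run | 27 | 0.0105 |
| south-west run | 43 | 0.0171 |
| south-west run | 61 | 0.0243 |
| south-west run | 82 | 0.0283 |
| south-west run | 100 | 0.0316 |
| south-west run | 130 | 0.0322 |
| east run | 4.7 | 0.0036 |
| east run | 14 | 0.0223 |
| east run | 27 | 0.0549 |
| east run | 43 | 0.0801 |
| east run | 61 | 0.0980 |
| east run | 82 | 0.1102 |
| east run | 100 | 0.1150 |
| east run | 130 | 0.1193 |
| north run | 4.7 | 0.0060 |
| north run | 14 | 0.0205 |
| north run | 27 | 0.0476 |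
| north run | 43 | 0.0670 |
| north run | 61 | 0.0793 |
| north run | 82 | 0.0795 |
| north run | 100 | 0.0828 |
| north run | 130 | 0.0831 |

(standard deviation of a reading: 0.001 M)

- reaction order in [substrate] at the outset, round the charge of the south-east run, defined at two percent of the substrate turned into target (one fixed amount of target, the same in the runs compared)
- reaction order in [partner] at the outset, round the charge of the south-east run, defined at two percent of the substrate turned into target
- target in the west run at 130 min, as a share of the substrate charged

- Overall: substrate + partner -> target.
- Constant volume, constant temperature.
- "The second partner" is partner.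
- An order is taken over about fifteen percent of the charge, up and down.

Two chemists argue over the orders. The first compares runs at one clock time. At 14 min, the south-east run holds 0.0106 M. The east run, with twice the substrate, holds 0.0223 M. The north run, with twice the partner, holds 0.0205 M. She treats amounts as rates and reads orders of 1.07 and 0.952.

The second chemist, whose reckoning I take as mine, objects. The orders are defined at one amount of target, and the south-east curve reads as having a lag (an induction period). The mean south-east rate reads 5.11 × 10⁻⁴ M min⁻¹ up to 4.7 min, and it is faster, 8.82 × 10⁻⁴ M min⁻¹, between 4.7 min and 14 min.

So let the rate r start from zero and grow in proportion to time. Target P is then a times time squared, with a constant a for each run, and r = 2√(aP). Time has dropped out. Divide the rates of two runs at the same P, and P drops out too. For north over south-east this gives 1.39, the same-target rate ratio ρ: the square root of the ratio of target amounts at one clock time.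

For east over south-east, ρ is 1.45. Taking logarithms against the charge ratios, I commit to orders of 0.536 in substrate and 0.476 in partner. These orders are taken across twice the charge, not the asked span round it. The squared time is an assumption. The reading of 0.0024 M carries a scatter of 0.001 M, too much to test it. The first chemist's reading is right for a curve rising straight from zero, where the amount ratio at one time equals the rate ratio at one amount. ρ says nothing about the west yield.

The forecast takes the clock side, with 0.8, 0.85 and 38%: “That suggests orders a little below one”.

The flask gives 0.61, 0.51 and 38.5%.

    substrate ⇌ intermediate + by-product (0.01764 min⁻¹, 0.1200 M⁻¹ min⁻¹)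
    intermediate + partner → target (0.3756 M⁻¹ min⁻¹)
    2 substrate → homo dimer (0.1152 M⁻¹ min⁻¹)
    substrate + partner + target → 2 target (1.398 M⁻² min⁻¹)

The substrate order stands above my 0.536, and the partner order is close to my 0.476. At the fixed amount of target, the north rate is 1.4 times the south-east rate, and ρ gave 1.39. That puts the south-east rate at that amount of target at 7.96 × 10⁻⁴ M min⁻¹. Now take the south-west run against the south-east run at 14 min. Its reading of 0.0023 M carries the same scatter of 0.001 M, and ρ is 0.466. ρ times that south-east rate is 3.71 × 10⁻⁴ M min⁻¹. The south-west flask's rate at that amount of target is 3.7 × 10⁻⁴ M min⁻¹.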